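**Retrosynthetic overview**
1. Both benzene rings are bought and none is built. Ring B is 2-amino-3-bromophenol 1, which already carries the C3–Br that no electrophilic bromination could place. Ring A is catechol 2.
2. Key disconnection: the diaryl ether C–O bond between C2 of ring B and the ring A oxygen. C2 becomes electrophilic as the carbene carbon of ortho-quinone diazide 3 (made from 1), and one O–H of 2 inserts to give bis-phenol 4.
3. Last disconnection: the two C–Br bonds para to the two free OH groups. Both are made on 4 in one operation (ring A first, giving 5, then ring B) to reach target 6.
4. No protecting group or redox adjustment is needed. The symmetry of 2 removes any question of which oxygen is arylated.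

Assumption 1: the target has no stereocentre and no hindered axis, so it is achiral and there is no enantiomer to select.
Assumption 2: the route has only two steps, so the list of three risks treats the two stages of step 1 as separate entries.

**Step 1**
Reactants: 1 2-amino-3-bromophenol; 2 catechol (benzene-1,2-diol)
Product: 4 3-bromo-2-(2-hydroxyphenoxy)phenol, via ortho-quinone diazide 3 (not isolated)
Conditions: (a) 1 added slowly to t-BuONO (1.02 equiv), 4 Å MS, DCE, 0 °C to rt, dark, then N2 sparge; (b) this solution added over 3 h to 2 (5 equiv), Rh2(OAc)4 (1 mol %), 4 Å MS, DCE, 60 °C, dark; excess 2 removed by water washes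
Reagents that add atoms: tert-butyl nitrite, CC(C)(C)ON=O (its nitrogen is held only in 3 and leaves as N2 on the way to 4)
Why: Proposed new method: aprotic diazotisation of the ortho-aminophenol gives the neutral ortho-quinone diazide 3, which Rh2(OAc)4 (divalent rhodium) decomposes with loss of N2 to an electrophilic rhodium quinoid carbene at C2 of ring B; a catechol oxygen adds to that carbon, the oxonium proton passes to the neighbouring carbonyl oxygen (relayed by the second catechol OH), and the ring re-aromatises as the metal leaves, so the aryl C–O bond forms exactly at the carbon that bore nitrogen, without base, copper or palladium, leaving C3–Br untouched and giving no dibenzodioxin closure; the sieves take up the water of stage (a), and hindered t-BuOH (1 equiv) is outnumbered by ten equivalents of catechol OH; symmetric 2 in excess also suppresses double arylation; the closest known reaction types are dirhodium-catalysed O–H insertion of diazonaphthoquinones into alcohols and of diazo esters into phenols, together with in-flask diazotisation/carbene transfer of amine salts, none of which has been shown for a monocyclic halogenated ortho-quinone diazide and a catechol to make a diaryl ether; no stereocentre is formed.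

**Step 2**
Reactants: 4 3-bromo-2-(2-hydroxyphenoxy)phenol
Product: 6 3,4-dibromo-2-(5-bromo-2-hydroxyphenoxy)phenol, via dibromide 5 (not isolated)
Conditions: NBS (2.05 equiv, two portions), MeCN, −20 °C to 0 °C, dark
Reagents that add atoms: N-bromosuccinimide, O=C1CCC(=O)N1Br
Why: This is an electrophilic aromatic bromination in which the free OH is the strongest donor in each ring and NBS in MeCN attacks para to it, so the bromine-free ring A reacts first (5) and ring B then reacts at C4 (para to OH, ortho to the existing Br), faster than the remaining ortho-to-OH site of ring A, which lies meta to its bromine; no stereocentre is formed.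

**Compound list**
1 | 2-amino-3-bromophenol | Nc1c(O)cccc1Br | starting material
2 | catechol (benzene-1,2-diol) | Oc1ccccc1O | starting material
3 | 5-bromo-6-diazocyclohexa-2,4-dien-1-one (ortho-quinone diazide of 1; not isolated) | O=C1C=CC=C(Br)C1=[N+]=[N-] | intermediate
4 | 3-bromo-2-(2-hydroxyphenoxy)phenol | Oc1ccccc1Oc1c(O)cccc1Br | intermediate
5 | 3-bromo-2-(5-bromo-2-hydroxyphenoxy)phenol (not isolated) | Oc1ccc(Br)cc1Oc1c(O)cccc1Br | intermediate
6 | 3,4-dibromo-2-(5-bromo-2-hydroxyphenoxy)phenol (achiral) | Oc1ccc(Br)cc1Oc1c(O)ccc(Br)c1Br | target

**Total step count:** 2. **Longest linear sequence:** 2.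

**Steps most likely to fail**

Risk 1: step 1, stage (b), the proposed new O–H insertion.
- Possible failures are Wolff ring contraction of the carbene, attack by a catechol ring carbon instead of oxygen (giving a biaryl), azo coupling, and slowing of the catalyst by catechol.
- The fallback uses known chemistry only. It sets out from 2 and comes back at 4.
- Catechol 2 (3 equiv) is heated with bought 3-bromo-2-fluorobenzaldehyde (O=Cc1cccc(Br)c1F) and K2CO3 in DMF at 80 °C under N2. This SNAr displaces the fluoride ortho to the formyl group, while the bromide meta to it is not activated. The product is 3-bromo-2-(2-hydroxyphenoxy)benzaldehyde F1.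
- Baeyer–Villiger oxidation with mCPBA in CH2Cl2 at rt moves the aryloxy-substituted aryl group onto oxygen and gives 3-bromo-2-(2-hydroxyphenoxy)phenyl formate F2.
- A catalytic amount of K2CO3 in MeOH cleaves the formate to 4. The key bond is still an aryl C–O bond, and the route grows by one to two steps.

Risk 2: step 2, the double bromination.
- Possible failures are bromination of ring B at C6 (ortho to OH) instead of the more crowded C4, and a second bromine entering ring A.
- The fallback sets out from 4 and comes back at 6. It exchanges the directing groups rather than the reagent.
- 4 is methylated on both oxygens (MeI, K2CO3, acetone, reflux) to 1-bromo-3-methoxy-2-(2-methoxyphenoxy)benzene F3.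
- Anisoles are brominated by NBS in MeCN essentially only para to OMe. Two equivalents therefore give first 1-bromo-2-(5-bromo-2-methoxyphenoxy)-3-methoxybenzene F4 and then 1,2-dibromo-3-(5-bromo-2-methoxyphenoxy)-4-methoxybenzene F5.
- BBr3 in CH2Cl2 (−78 °C to rt) removes both methyl groups and gives 6.

Risk 3: step 1, stage (a), the in-flask diazotisation.
- Possible failures are triazene or azo coupling of 3 with unreacted 1, left-over nitrite attacking catechol or the catalyst, and carried-over water or t-BuOH trapping the carbene.
- The fallback sets out from 1 and comes back at 3. It replaces the one-flask aprotic nitrosation with a classical aqueous diazotisation and an isolated salt.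
- 1 is treated with NaNO2 in aqueous HBF4 at 0 °C. The precipitated 2-bromo-6-hydroxybenzenediazonium tetrafluoroborate F6 is filtered off and washed with cold ether.
- The salt is shaken in CH2Cl2 with aqueous NaHCO3. The dried organic layer holds 3 free of alcohol, water and nitrite, and after a solvent switch to DCE it enters stage (b) of step 1 unchanged.

**Further compounds**
F1 | step 1 | 3-bromo-2-(2-hydroxyphenoxy)benzaldehyde | O=Cc1cccc(Br)c1Oc1ccccc1O
F2 | step 1 | 3-bromo-2-(2-hydroxyphenoxy)phenyl formate | O=COc1cccc(Br)c1Oc1ccccc1O
F3 | step 2 | 1-bromo-3-methoxy-2-(2-methoxyphenoxy)benzene | COc1ccccc1Oc1c(OC)cccc1Br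
F4 | step 2 | 1-bromo-2-(5-bromo-2-methoxyphenoxy)-3-methoxybenzene | COc1ccc(Br)cc1Oc1c(OC)cccc1Br
F5 | step 2 | 1,2-dibromo-3-(5-bromo-2-methoxyphenoxy)-4-methoxybenzene | COc1ccc(Br)cc1Oc1c(OC)ccc(Br)c1Br
F6 | step 1 | 2-bromo-6-hydroxybenzenediazonium tetrafluoroborate | Oc1cccc(Br)c1[N+]#N.F[B-](F)(F)F
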